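Ring A (C10, C1, C2, C3, C4, C5) is disconnected at C3–C4, between a methylene and the gem-dimethyl carbon next to the C5 methine. Read backwards, C4 with its two methyl groups is an isopropenyl group on C5, the side chain of (R)-carvone, and C3 is an aldehyde. Both carbons are electrophilic, so they are joined by radical polarity reversal. Iron-hydride hydrogen-atom transfer makes the tertiary C4 radical, which closes onto the C3 sulfonylhydrazone, and loss of sulfinate and N2 leaves CH2. The precursor is ring B alone, carrying both spiro heterocycles, the 6β-acetate, the isopropenyl group and a 3-oxopropyl chain on C10.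

Key step: step 12

Remark: labdane numbering is used for all compounds (C17 on C8, C18/C19 on C4, C20 on C10). β is the face of the C10 methyl group, and stereocentres that are erased later are left open in the SMILES.

Step 1
Reactants: 1 (R)-(−)-carvone
Product: 3 (5R,6S)-6-methylcarvone (methyl trans to the isopropenyl group), via lithium dienolate 2 (not isolated)
Conditions: LDA, THF, −78 °C; MeI, −78 → 0 °C
Reagents that add atoms: iodomethane, CI
Why: Kinetic α′-deprotonation and enolate alkylation place the future C20 methyl group on C10; the new centre is provisional because step 2 re-enolises it.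

Step 2
Reactants: 3 (5R,6S)-6-methylcarvone
Product: 5 (5S,6S)-6-allyl-6-methylcarvone (allyl trans to the isopropenyl group), via lithium enolate 4 (not isolated)
Conditions: LDA, THF–DMPU, −78 °C; allyl bromide, −78 → 0 °C
Reagents that add atoms: allyl bromide, C=CCBr
Why: In this enolate alkylation allyl bromide should approach the tetrasubstituted enolate anti to the neighbouring isopropenyl group, which sets quaternary C10 with the C20 methyl β (cis to isopropenyl) and the C1–C3 chain α.

Step 3
Reactants: 6 (R)-4-(2-hydroxyethyl)-2,2-dimethyl-1,3-dioxolane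
Product: 7 (R)-4-(2-iodoethyl)-2,2-dimethyl-1,3-dioxolane
Conditions: I2, PPh3, imidazole, CH2Cl2, 0 °C → rt
Reagents that add atoms: iodine, II
Why: The Appel reaction substitutes only the primary carbon (future C11), so the stereocentre (future C13) is untouched.

Step 4
Reactants: 7 (R)-4-(2-iodoethyl)-2,2-dimethyl-1,3-dioxolane; 5 (5S,6S)-6-allyl-6-methylcarvone
Product: 9 14,15-dinor-3,4-seco-labda-2,4(18),7-triene-9,13,16-triol 13,16-acetonide (13R; C9 open), via alkyllithium 8 (not isolated)
Conditions: 7, t-BuLi (2 equiv), Et2O–pentane, −78 °C; 5, −78 → −40 °C; H2O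
Reagents that add atoms: none
Why: Iodine–lithium exchange and 1,2-addition of the primary alkyllithium to the enone carbonyl, which has no α-hydrogen left, form C9–C11; the C9 carbinol centre may be a mixture because step 5 erases it.

Step 5
Reactants: 9 seco-labdatriene tertiary alcohol acetonide
Product: 10 (13R)-9α,13-epoxy-14,15-dinor-3,4-seco-labda-2,4(18),7-trien-16-ol
Conditions: camphorsulfonic acid (5 mol %), CH2Cl2, −20 → 0 °C, Et3N quench at full conversion
Reagents that add atoms: none
Why: In this acid-catalysed SN1 allylic etherification the C7–C8–C9 allyl cation is captured in a five-membered ring by the proximal dioxolane oxygen on C13 (the distal oxygen would need a bridged oxonium ion), from the α face anti to the perpendicular C10 methyl group, and the water set free cleaves the resulting oxocarbenium ion, so C9 is set kinetically and C13 keeps its C–O bond.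

Step 6
Reactants: 10 spiro-tetrahydrofuran primary alcohol
Product: 12 16-O-diazoacetate of 10, via glyoxylate tosylhydrazone ester 11 (not isolated)
Conditions: TsNHN=CHCOCl, PhNMe2, CH2Cl2, 0 °C; Et3N, 0 °C → rt
Reagents that add atoms: glyoxylic acid chloride p-toluenesulfonylhydrazone, O=C(Cl)/C=N/NS(=O)(=O)c1ccc(C)cc1
Why: Acylation of the only hydroxy group is followed by base-induced loss of sulfinate (Bamford–Stevens-type diazo formation), which gives the diazoacetate without touching a stereocentre.

Step 7
Reactants: 12 16-O-diazoacetate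
Product: 13 (13S)-9α,13-epoxy-3,4-seco-labda-2,4(18),7-trien-16,15-olide
Conditions: Rh2(cap)4 (1 mol %), CH2Cl2, reflux, slow addition of 12
Reagents that add atoms: none
Why: Rhodium-carbenoid 1,5 C–H insertion into the tertiary, ether-activated C13–H bond (the known route from 2-alkoxyethyl diazoacetates to 4-alkoxy-γ-butyrolactones) proceeds with retention, so quaternary C13 inherits the configuration of 6, and the carboxamidate ligands disfavour cyclopropanation and oxonium-ylide formation.

Step 8
Reactants: 13 spiro-lactone triene
Product: 15 9α,13-epoxy-6-oxo-3,4-seco-labda-2,4(18),7-trien-16,15-olide, via C6 tert-butyl peroxide 14 (not isolated)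
Conditions: Cl4NHPI (20 mol %), t-BuOOH, pyridine, LiClO4, acetone, RVC electrodes, constant current, rt
Reagents that add atoms: tert-butyl hydroperoxide, CC(C)(C)OO
Why: In this N-oxyl-mediated anodic allylic C–H oxidation the weakest C–H (C6–H, next to the only trisubstituted alkene) is abstracted, the allyl radical is trapped at the less hindered C6, and loss of t-BuOH gives the enone; isopropenyl and terminal vinyl groups are known to survive this type of oxidation.

Step 9
Reactants: 15 Δ7-6-ketone
Product: 16 9α,13-epoxy-6-oxo-3,4-seco-labda-2,4(18)-dien-16,15-olide (8βH; C17 methyl α)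
Conditions: IPrCuCl (5 mol %), NaOt-Bu (5 mol %), (EtO)2MeSiH, t-BuOH, toluene, rt
Reagents that add atoms: none
Why: In this copper hydride 1,4-reduction, hydride should reach C8 from the β face, anti to the perpendicular C9–O bond (Felkin–Anh-like, chair-like axial attack), which makes the C17 methyl equatorial (α); isolated alkenes and the lactone are inert.

Step 10
Reactants: 16 saturated 6-ketone
Product: 18 6β-acetoxy-9α,13-epoxy-3,4-seco-labda-2,4(18)-dien-16,15-olide, via lithium 6β-alkoxide 17 (not isolated)
Conditions: L-Selectride, THF, −78 °C; Ac2O, DMAP (cat.), −78 °C → rt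
Reagents that add atoms: acetic anhydride, CC(=O)OC(C)=O
Why: The bulky trialkylborohydride attacks the ketone equatorially from the α face, because the axial C10 methyl blocks the β face, which gives the axial 6β-alkoxide for acetylation in situ while it is not yet flanked by a C4 quaternary carbon.

Step 11
Reactants: 18 6β-acetate with allyl and isopropenyl groups
Product: 19 6β-acetoxy-9α,13-epoxy-3-oxo-3,4-seco-labd-4(18)-en-16,15-olide
Conditions: PdCl2(PhCN)2, CuCl2·2H2O, AgNO2 (all cat.), t-BuOH–MeNO2, O2 (1 atm), rt
Reagents that add atoms: dioxygen, O=O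
Why: The nitrite-modified aldehyde-selective Wacker oxidation is established for allyl groups on quaternary carbons, where Markovnikov attack at C2 is hindered, and the 1,1-disubstituted isopropenyl group does not react.

Step 12
Reactants: 19 3-oxo-3,4-seco-labdene
Product: 23 target, via tosylhydrazone 20 (not isolated), via cyclised tosylhydrazine 21 (not isolated), via diazene 22 (not isolated)
Conditions: TsNHNH2, EtOH, rt; Fe(acac)3 (30 mol %), PhSiH3, EtOH (0.02 M), 60 °C; then 75 °C until N2 evolution ends
Reagents that add atoms: none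
Why: Condensation gives the N-tosylhydrazone 20, and an iron(III) hydride formed from Fe(acac)3 and PhSiH3 then transfers a hydrogen atom to the CH2 terminus of the only alkene (Markovnikov MHAT), so the isopropenyl group becomes the tertiary C4 radical that already carries both methyl groups. This nucleophilic radical adds to the electrophilic C3 of the C=N bond, the hydrazinyl radical is reduced by Fe(II)/EtOH to 21, and on heating 21 loses p-toluenesulfinic acid to the diazene 22, which expels N2 and leaves C3 as CH2. The closest known reaction types are the iron-catalysed MHAT reductive coupling of alkenes with hydrazones (inter- and intramolecular) and the traceless hydromethylation of alkenes with formaldehyde sulfonylhydrazones, whose C–N cleavage is that of the Caglioti reduction. Ring A closes in the 6-exo-trig mode through a chair-like transition state in which the two reacting arms are the equatorial substituents on C5 and C10 of the ring B chair. No lasting stereocentre is created (C4 bears two methyl groups and the C3 centre of 21 is erased), and the trans ring fusion follows from the C5 and C10 configurations fixed by carvone and step 2. The step needs hydrogen-atom transfer to one alkene only and cyclisation faster than radical reduction: 19 holds a single C=C bond, the C=N acceptor is far more radicophilic than the ester carbonyls, high dilution disfavours bimolecular quenching, and the neutral medium spares the base-labile β-alkoxy lactone and the acetate.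

Compound list
1 | (R)-(−)-carvone | CC1=CC[C@H](CC1=O)C(C)=C | starting material
2 | lithium dienolate of carvone | CC1=CC[C@H](C=C1O[Li])C(C)=C | intermediate
3 | (5R,6S)-6-methylcarvone | O=C1C(C)=CC[C@@H](C(C)=C)[C@@H]1C | intermediate
4 | lithium enolate of 6-methylcarvone | [Li]OC1=C(C)[C@H](C(C)=C)CC=C1C | intermediate
5 | (5S,6S)-6-allyl-6-methylcarvone | O=C1C(C)=CC[C@@H](C(C)=C)[C@]1(C)CC=C | intermediate
6 | (R)-4-(2-hydroxyethyl)-2,2-dimethyl-1,3-dioxolane | OCC[C@@H]1COC(C)(C)O1 | starting material
7 | (R)-4-(2-iodoethyl)-2,2-dimethyl-1,3-dioxolane | ICC[C@@H]1COC(C)(C)O1 | intermediate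
8 | (R)-2-(2,2-dimethyl-1,3-dioxolan-4-yl)ethyllithium | [Li]CC[C@@H]1COC(C)(C)O1 | intermediate
9 | 14,15-dinor-3,4-seco-labda-2,4(18),7-triene-9,13,16-triol 13,16-acetonide (C9 open) | CC1=CC[C@@H](C(C)=C)[C@](C)(CC=C)C1(O)CC[C@@H]2COC(C)(C)O2 | intermediate
10 | (13R)-9α,13-epoxy-14,15-dinor-3,4-seco-labda-2,4(18),7-trien-16-ol | CC1=CC[C@@H](C(C)=C)[C@](C)(CC=C)[C@@]12CC[C@H](CO)O2 | intermediate
11 | 16-O-glyoxylate tosylhydrazone of 10 | CC1=CC[C@@H](C(C)=C)[C@](C)(CC=C)[C@@]12CC[C@H](COC(=O)/C=N/NS(=O)(=O)c3ccc(C)cc3)O2 | intermediate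
12 | 16-O-diazoacetate of 10 | CC1=CC[C@@H](C(C)=C)[C@](C)(CC=C)[C@@]12CC[C@H](COC(=O)C=[N+]=[N-])O2 | intermediate
13 | (13S)-9α,13-epoxy-3,4-seco-labda-2,4(18),7-trien-16,15-olide | CC1=CC[C@@H](C(C)=C)[C@](C)(CC=C)[C@@]12CC[C@]3(COC(=O)C3)O2 | intermediate
14 | 6-(tert-butylperoxy) derivative of 13 (C6 open) | CC1=CC(OOC(C)(C)C)[C@@H](C(C)=C)[C@](C)(CC=C)[C@@]12CC[C@]3(COC(=O)C3)O2 | intermediate
15 | 9α,13-epoxy-6-oxo-3,4-seco-labda-2,4(18),7-trien-16,15-olide | CC1=CC(=O)[C@@H](C(C)=C)[C@](C)(CC=C)[C@@]12CC[C@]3(COC(=O)C3)O2 | intermediate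
16 | 9α,13-epoxy-6-oxo-3,4-seco-labda-2,4(18)-dien-16,15-olide (8βH) | O=C1C[C@@H](C)[C@]2(CC[C@]3(COC(=O)C3)O2)[C@@](C)(CC=C)[C@@H]1C(C)=C | intermediate
17 | lithium 6β-alkoxide from 16 | [Li]O[C@@H]1C[C@@H](C)[C@]2(CC[C@]3(COC(=O)C3)O2)[C@@](C)(CC=C)[C@@H]1C(C)=C | intermediate
18 | 6β-acetoxy-9α,13-epoxy-3,4-seco-labda-2,4(18)-dien-16,15-olide | CC(=O)O[C@@H]1C[C@@H](C)[C@]2(CC[C@]3(COC(=O)C3)O2)[C@@](C)(CC=C)[C@@H]1C(C)=C | intermediate
19 | 6β-acetoxy-9α,13-epoxy-3-oxo-3,4-seco-labd-4(18)-en-16,15-olide | CC(=O)O[C@@H]1C[C@@H](C)[C@]2(CC[C@]3(COC(=O)C3)O2)[C@@](C)(CCC=O)[C@@H]1C(C)=C | intermediate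
20 | (E)-N-tosylhydrazone of 19 | CC(=O)O[C@@H]1C[C@@H](C)[C@]2(CC[C@]3(COC(=O)C3)O2)[C@@](C)(CC/C=N/NS(=O)(=O)c4ccc(C)cc4)[C@@H]1C(C)=C | intermediate
21 | 3-(2-tosylhydrazinyl) derivative of the target (C3 open) | CC(=O)O[C@@H]1C[C@@H](C)[C@]2(CC[C@]3(COC(=O)C3)O2)[C@@]2(C)CCC(NNS(=O)(=O)c4ccc(C)cc4)C(C)(C)[C@H]12 | intermediate
22 | 3-diazenyl derivative of the target (C3 open) | CC(=O)O[C@@H]1C[C@@H](C)[C@]2(CC[C@]3(COC(=O)C3)O2)[C@@]2(C)CCC(N=N)C(C)(C)[C@H]12 | intermediate
23 | target | CC(=O)O[C@@H]1C[C@@H](C)[C@]2(CC[C@]3(COC(=O)C3)O2)[C@@]2(C)CCCC(C)(C)[C@H]12 | target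

Total step count: 12. Longest linear sequence: 11 (steps 1, 2 and 4–12).

Steps most likely to fail

Step 12. The tertiary radical may be quenched by a second hydrogen-atom transfer before it reaches C3, which would hydrogenate the isopropenyl group. The sulfonylhydrazone may also decompose before cyclisation. The fallback sets out from 19, comes back at 23 and uses no radical chemistry.
- Wittig methylenation of 19 (Ph3P=CH2, THF, −78 °C) should give the but-3-enyl isopropenyl diene F1.
- Ring-closing metathesis with a second-generation ruthenium catalyst should close ring A as the C3=C4 trisubstituted cyclohexene F2.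
- Simmons–Smith cyclopropanation (Et2Zn, CH2I2) should give the 3,4-methano compound F3; either face serves.
- Hydrogenolysis of the less hindered C3–CH2 bond (H2, PtO2, AcOH) turns the bridge into the second C4 methyl group and gives 23.

Step 8. Hydrogen abstraction may occur at competing allylic sites (C5–H, C1–H2, the methyl groups), or over-oxidation may set in. The fallback sets out from 13, comes back at 15, and relies on the nucleophilicity of the trisubstituted alkene instead of C–H bond strength.
- mCPBA should epoxidise only the Δ7 alkene to the 7,8-epoxide F4.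
- PhSeNa should open it at the secondary C7 to the 8-hydroxy-7-selenide F5.
- H2O2 should trigger syn-elimination towards C6 to the tertiary allylic alcohol F6.
- Babler–Dauben oxidative transposition with PCC moves the oxygen to C6 and gives 15. The C7 and C8 centres of F4–F6 are erased, so either epoxide face converges.

Step 9. Hydride transfer to the congested β-carbon C8 may be slow or face-unselective, and 1,2-reduction may compete. The fallback sets out from 15 and comes back at 16, and it moves the control element from substrate to catalyst. The enone is activated as an iminium ion with a chiral primary-amine salt, and a Hantzsch ester serves as hydride donor (organocatalytic transfer hydrogenation). The catalyst enantiomer is chosen to deliver hydride to the β face, and the isolated alkenes stay inert. This fallback makes no new compound (F0).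

Further compounds
F1 | step 12 | 6β-acetoxy-9α,13-epoxy-3-methylidene-3,4-seco-labd-4(18)-en-16,15-olide | CC(=O)O[C@@H]1C[C@@H](C)[C@]2(CC[C@]3(COC(=O)C3)O2)[C@@](C)(CCC=C)[C@@H]1C(C)=C
F2 | step 12 | 6β-acetoxy-9α,13-epoxy-19-norlabd-3-en-16,15-olide | CC(=O)O[C@@H]1C[C@@H](C)[C@]2(CC[C@]3(COC(=O)C3)O2)[C@@]2(C)CCC=C(C)[C@H]12
F3 | step 12 | 6β-acetoxy-9α,13-epoxy-3,4-methano-19-norlabdan-16,15-olide (C3 and C4 open) | CC(=O)O[C@@H]1C[C@@H](C)[C@]2(CC[C@]3(COC(=O)C3)O2)[C@@]2(C)CCC4CC4(C)[C@H]12
F4 | step 8 | 7,8-epoxide of 13 (C7 and C8 open) | CC12OC1C[C@@H](C(C)=C)[C@](C)(CC=C)[C@@]23CC[C@]4(COC(=O)C4)O3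
F5 | step 8 | 8-hydroxy-7-(phenylselanyl) derivative of 13 (C7 and C8 open) | CC1(O)C([Se]c2ccccc2)C[C@@H](C(C)=C)[C@](C)(CC=C)[C@@]13CC[C@]4(COC(=O)C4)O3
F6 | step 8 | 9α,13-epoxy-8-hydroxy-3,4-seco-labda-2,4(18),6-trien-16,15-olide (C8 open) | CC1(O)C=C[C@@H](C(C)=C)[C@](C)(CC=C)[C@@]13CC[C@]4(COC(=O)C4)O3
F0 | step 9 | none | none
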